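(The readings were computed on assumed constants, and the scatter is random.)

The trap with two runs of different strength is to read them at equal minutes. The south-west run at 4.00 min shows 6.2% starting material and 32.8% first product, and I doubt those figures belong to the north-west flask.

| flask | starting material | reagent | scavenger | remark | time |
|---|---|---|---|---|---|
| north-west | 10 mM | 4 equiv | 1.5 equiv | the very flask that is asked about, followed so far |  |
| south-west | 15 mM | 4 equiv | 1.5 equiv | run made earlier |  |
| flask | 10 mM | 4.00 equiv | 1.50 equiv |  | 4.0 min |

north-west run (percent of the starting material charged)

| time / s | starting material / % | first product / % |
|---|---|---|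
| 10.0 | 74.2 | 11.7 |
| 20.0 | 58.9 | 19.6 |
| 30.0 | 48.3 | 26.3 |
| 50.0 | 36.6 | 34.2 |
| 80.0 | 27.6 | 41.0 |
| 90.0 | 25.2 | 42.6 |

south-west run (percent of the starting material charged)

| time / min | starting material / % | first product / % |
|---|---|---|
| 0.667 | 30.0 | 36.6 |
| 1.33 | 18.7 | 43.9 |
| 2.00 | 13.7 | 43.7 |
| 2.50 | 10.3 | 41.7 |
| 3.00 | 8.9 | 38.8 |
| 4.00 | 6.2 | 32.8 |

(scatter of a reading: 0.3 percentage points)

- the numbers in the tables scatter by 0.3 percentage points (one standard deviation)
- a reading or a percentage of first product counts all its forms, free or not
- a reading of starting material is of its free form alone

1. amount of starting material at 4.0 min, in percent of the starting material charged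
2. amount of first product at 4.0 min, in percent of the starting material charged
3. amount of bis adduct at 4.0 min, in percent of the starting material charged
4. amount of tris adduct at 4.0 min, in percent of the starting material charged

My rule is a guess: with equal equivalents, two flasks stand alike when charged reagent strength times time is equal, as in a pseudo-first-order view with reagent frozen at its charge. For the north-west flask at 4.0 min, that points to 2.67 min on the south-west run, the equal-dose time.

The objection is that the rule is untested, so I test it. The south-west reading at 0.667 min should match the north-west run at 60.0 s, where interpolation gives 36.5% first product against 36.6% read. Starting material fails: 33.6% against 30.0%, so the stronger run reads lower.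

Interpolating the south-west readings at the equal-dose time gives 40.7% first product and 9.83% starting material. I keep the first of these, and scaling the second by the ratio just found, I commit to 11.0% starting material. Neither bis nor tris adduct was read, so the rule cannot split them.

The forecast says 10.5% starting material, 42.5% first product, 32% bis adduct and 5.5% tris adduct, higher than mine on first product and lower on starting material, with “a third step about threefold slower”.

The flask gives 10.2% starting material, 40.9% first product, 20.4% bis adduct and 17.2% tris adduct, so the forecast's bis stands 12 percentage points high. The forward rate constant of the making of tris adduct is 1.3 times that of the making of bis adduct.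

    starting material + reagent → first product + released group (k = 0.349 M⁻¹ s⁻¹)
    reagent + first product → bis adduct + released group (k = 0.179 M⁻¹ s⁻¹)
    reagent + bis adduct ⇌ tris adduct + released group (K = 1.32, k = 0.230 M⁻¹ s⁻¹)
    starting material + first product ⇌ idle adduct A, settled at all times (K = 180 M⁻¹)
    starting material + released group ⇌ idle adduct B, settled at all times (K = 270 M⁻¹)
    scavenger + released group → scavenged by-product (k = 4.24 M⁻¹ s⁻¹)

The first product interpolated on the south-west run at the equal-dose time of 2.67 min is 40.7%, which lies 0.20 points below the flask's value.

The neighbour with 1.60 equiv of reagent does not have the equivalents of the north-west run, so using the rule there stretches it beyond what it holds fixed. Stretched so, it points to 96.0 s on the north-west run, and extending that run's last readings gives 43.6% first product and 23.8% starting material. That neighbour gives 43.8% first product and 29.1% starting material, so its starting material stands above the reckoning.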